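**Retrosynthetic overview** (azulene locants: ring A = C1–C2–C3–C3a–C8a, ring B = C3a–C4–C5–C6–C7–C8–C8a)

- The target is cut at the C4–O ester bond, then at the C4 carbinol (hydroxyl-directed reduction of a C4 ketone), then at two auxiliary ester groups on C7 (decarboxylation).
- Key disconnection: ring B is opened at C6–C7 and C8–C8a. This removes C7–C8 as diethyl 2-methylidenepropanedioate and leaves a ring-A ynone with an exocyclic methylene on C8a. Forward, one radical–polar crossover (5+2) annulation should make both bonds, the C8a quaternary centre, the trans ring fusion and the C5=C6 enone.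
- Enabling feature: C7 and C8 are two adjacent, unsubstituted CH2 carbons of ring B. They lie between C8a (methyl-bearing ring-fusion carbon, reachable as a tertiary radical from C=CH2) and C6 (methyl-bearing alkene carbon β to the C4 oxygen, i.e. the β-carbon of a C4 ynone).
- Ring A is bought as 3-methylcyclopent-2-en-1-one. C3 is set by isopropyl addition to an enantioenriched epoxy ketone (temporary epoxide); C3a by a [2,3]-Wittig rearrangement that also delivers the exocyclic methylene.
- Order of ring formation: ring A from the start, ring B in the key step.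

Key step: step 9

Assumption: diethyl 2-methylidenepropanedioate is used as the commercial stabilised monomer, distilled before use; the cinchona catalyst enantiomer in step 3 is the one that gives the (1R,5S) epoxide.

**Step 1**
Reactants: 1 3-methylcyclopent-2-en-1-one
Product: 2 3-(bromomethyl)cyclopent-2-en-1-one
Conditions: NBS, AIBN (cat.), PhCF3, reflux
Reagents that add atoms: N-bromosuccinimide, O=C1CCC(=O)N1Br
Why: Wohl–Ziegler allylic bromination, in which hydrogen abstraction at the γ-methyl group gives the carbonyl-conjugated exocyclic allyl radical; no stereocentre is involved.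

**Step 2**
Reactants: 2 3-(bromomethyl)cyclopent-2-en-1-one; 3 but-2-yn-1-ol
Product: 4 3-[(but-2-yn-1-yloxy)methyl]cyclopent-2-en-1-one
Conditions: Ag2O, 4 Å MS, CH2Cl2, rt, dark
Reagents that add atoms: none
Why: Silver-assisted Williamson-type etherification of the reactive allylic bromide under non-basic conditions, which should avoid deprotonation of the vinylogous enone.

**Step 3**
Reactants: 4 3-[(but-2-yn-1-yloxy)methyl]cyclopent-2-en-1-one
Product: 5 (1R,5S)-5-[(but-2-yn-1-yloxy)methyl]-6-oxabicyclo[3.1.0]hexan-2-one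
Conditions: 9-amino-9-deoxy-epi-quinidine·2CF3CO2H (10 mol %), 50% aq H2O2, dioxane, 50 °C
Reagents that add atoms: hydrogen peroxide, OO
Why: Amine-catalysed asymmetric Weitz–Scheffer epoxidation of a cyclic enone, in which the chiral primary-amine salt forms the iminium ion and directs hydroperoxide to one face, so both epoxide carbons are set together.

**Step 4**
Reactants: 5 (1R,5S)-5-[(but-2-yn-1-yloxy)methyl]-6-oxabicyclo[3.1.0]hexan-2-one
Product: 6 (1S,2R,5S)-5-[(but-2-yn-1-yloxy)methyl]-2-(propan-2-yl)-6-oxabicyclo[3.1.0]hexan-2-ol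
Conditions: i-PrMgCl, CeCl3, THF, −78 °C
Reagents that add atoms: isopropylmagnesium chloride, CC(C)[Mg]Cl
Why: Organocerium 1,2-addition to the easily enolised ketone; the reagent should attack anti to the epoxide oxygen, so the new tertiary carbinol (R) carries its OH cis to the epoxide.

**Step 5**
Reactants: 6 (1S,2R,5S)-5-[(but-2-yn-1-yloxy)methyl]-2-(propan-2-yl)-6-oxabicyclo[3.1.0]hexan-2-ol
Product: 7 (1R)-3-[(but-2-yn-1-yloxy)methyl]-1-(propan-2-yl)cyclopent-2-en-1-ol
Conditions: MeReO3 (5 mol %), PPh3, toluene, 60 °C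
Reagents that add atoms: none
Why: Rhenium-catalysed oxygen-atom transfer from the epoxide to the phosphine (epoxide deoxygenation) restores the ring alkene; the carbinol centre is untouched, so the epoxide has served only as a temporary stereocontrol element.

**Step 6**
Reactants: 7 (1R)-3-[(but-2-yn-1-yloxy)methyl]-1-(propan-2-yl)cyclopent-2-en-1-ol
Product: 8 {[(1R)-3-[(but-2-yn-1-yloxy)methyl]-1-(propan-2-yl)cyclopent-2-en-1-yl]oxy}(triethyl)silane
Conditions: TESOTf, 2,6-lutidine, CH2Cl2, −78 °C
Reagents that add atoms: triethylsilyl trifluoromethanesulfonate, CC[Si](CC)(CC)OS(=O)(=O)C(F)(F)F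
Why: Silyl triflate silylation of a hindered tertiary alcohol; the ether masks O3, because a free β-hydroxy ynone would later close to a dihydropyranone.

**Step 7**
Reactants: 8 {[(1R)-3-[(but-2-yn-1-yloxy)methyl]-1-(propan-2-yl)cyclopent-2-en-1-yl]oxy}(triethyl)silane
Product: 9 1-[(1S,2R)-5-methylidene-2-(propan-2-yl)-2-[(triethylsilyl)oxy]cyclopentyl]but-2-yn-1-ol (carbinol carbon: either configuration)
Conditions: n-BuLi, THF, −78 °C; AcOH, −78 °C
Reagents that add atoms: none
Why: [2,3]-Wittig rearrangement of the propargylic carbanion through a five-membered envelope transition state; the C3a–C4 bond should form on the ring face opposite the isopropyl group (the face of the C3 oxygen, whose silyl group can turn away), which sets C3a and creates the exocyclic methylene, while the C4 carbinol configuration is irrelevant.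

**Step 8**
Reactants: 9 1-[(1S,2R)-5-methylidene-2-(propan-2-yl)-2-[(triethylsilyl)oxy]cyclopentyl]but-2-yn-1-ol
Product: 10 1-[(1R,2R)-5-methylidene-2-(propan-2-yl)-2-[(triethylsilyl)oxy]cyclopentyl]but-2-yn-1-one
Conditions: Dess–Martin periodinane, NaHCO3, CH2Cl2, 0 °C
Reagents that add atoms: none
Why: Dess–Martin oxidation under buffered neutral conditions should give the ynone without moving the β,γ-alkene into conjugation or epimerising C3a.

**Step 9**
Reactants: 10 1-[(1R,2R)-5-methylidene-2-(propan-2-yl)-2-[(triethylsilyl)oxy]cyclopentyl]but-2-yn-1-one; 11 diethyl 2-methylidenepropanedioate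
Product: 13 diethyl (3R,3aR,8aR)-6,8a-dimethyl-4-oxo-3-(propan-2-yl)-3-[(triethylsilyl)oxy]-1,2,3,3a,4,8a-hexahydroazulene-7,7(8H)-dicarboxylate, via Giese adduct 12 (not isolated)
Conditions: Fe(acac)3 (30 mol %), PhSiH2(Oi-Pr), 11 (3 equiv), THF/i-PrOH, 0 °C to rt; then Cs2CO3 (0.2 equiv), rt
Reagents that add atoms: none
Why: Proposed new method: iron-hydride hydrogen-atom transfer to the exocyclic 1,1-disubstituted alkene should give the tertiary C8a radical (the methylene carbon becomes the angular methyl), which adds to the methylidenemalonate (C8–C8a); the malonyl radical is reduced by divalent iron to the malonate anion, which closes ring B by conjugate addition to the ynone β-carbon (C6–C7) and is protonated to the enone. The closest known reaction types are iron-hydride reductive olefin cross-coupling (Giese addition of tertiary radicals made by hydrogen-atom transfer) and radical–polar crossover annulation in which the reduced adduct is trapped by a carbonyl group; new here are the ynone as the polar trap and the seven-membered ring. Ring B closes in the 7-endo-dig mode, which the polarisation of the ynone enforces (attack at C6, not at C5; addition to the C4 carbonyl would be a reversible malonate aldol). C8a is set by approach of the acceptor to the radical face anti to the adjacent butynoyl group on C3a, which is also the face away from the silyloxy group, so the ring fusion should be trans; C3 and C3a are carried through unchanged. The step needs hydrogen-atom transfer to the electron-rich alkene in the presence of the ynone and capture of the radical by the malonate acceptor before anything else: the 1,1-disubstituted alkene is the best hydrogen-atom acceptor present, the methylidenemalonate is in excess and far more radicophilic than the β-substituted ynone, and the catalytic carbonate only completes the Michael closure of any protonated adduct 12.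

**Step 10**
Reactants: 13 diethyl (3R,3aR,8aR)-6,8a-dimethyl-4-oxo-3-(propan-2-yl)-3-[(triethylsilyl)oxy]-1,2,3,3a,4,8a-hexahydroazulene-7,7(8H)-dicarboxylate
Product: 15 (3R,3aR,8aS)-6,8a-dimethyl-3-(propan-2-yl)-3-[(triethylsilyl)oxy]-2,3,3a,7,8,8a-hexahydroazulen-4(1H)-one, via monoester 14 (not isolated)
Conditions: LiCl, H2O, DMSO, 150 °C
Reagents that add atoms: none
Why: Krapcho dealkoxycarbonylation, twice: the first ester leaves as a malonate and the second as a vinylogous β-keto ester through the dienolate of the enone, whose γ-protonation should return the conjugated C5=C6 enone; the neutral halide conditions should leave C3a–H and the silyl ether alone, and no stereocentre is created.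

**Step 11**
Reactants: 15 (3R,3aR,8aS)-6,8a-dimethyl-3-(propan-2-yl)-3-[(triethylsilyl)oxy]-2,3,3a,7,8,8a-hexahydroazulen-4(1H)-one
Product: 16 (3R,3aR,8aS)-3-hydroxy-6,8a-dimethyl-3-(propan-2-yl)-2,3,3a,7,8,8a-hexahydroazulen-4(1H)-one
Conditions: HF·pyridine, pyridine, THF, 0 °C to rt
Reagents that add atoms: none
Why: Buffered fluoride cleavage of the tertiary silyl ether frees O3 without the retro-aldol or dehydration that base or strong acid could cause in the β-hydroxy ketone.

**Step 12**
Reactants: 16 (3R,3aR,8aS)-3-hydroxy-6,8a-dimethyl-3-(propan-2-yl)-2,3,3a,7,8,8a-hexahydroazulen-4(1H)-one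
Product: 17 (3R,3aS,4S,8aS)-6,8a-dimethyl-3-(propan-2-yl)-1,2,3,3a,4,7,8,8a-octahydroazulene-3,4-diol
Conditions: Me4NBH(OAc)3, MeCN/AcOH, −20 °C
Reagents that add atoms: none
Why: Hydroxyl-directed Evans–Saksena 1,2-reduction; the borohydride bound to the C3 oxygen should deliver hydride intramolecularly to the face of the C4 carbonyl on which that oxygen sits, giving the 1,3-anti diol (4S) without conjugate reduction.

**Step 13**
Reactants: 17 (3R,3aS,4S,8aS)-6,8a-dimethyl-3-(propan-2-yl)-1,2,3,3a,4,7,8,8a-octahydroazulene-3,4-diol; 18 4-(acetyloxy)benzoyl chloride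
Product: 19 (3R,3aS,4S,8aS)-3-hydroxy-6,8a-dimethyl-3-(propan-2-yl)-1,2,3,3a,4,7,8,8a-octahydroazulen-4-yl 4-(acetyloxy)benzoate
Conditions: pyridine, DMAP (cat.), CH2Cl2, 0 °C to rt
Reagents that add atoms: none
Why: DMAP-catalysed acylation; the secondary allylic C4 hydroxyl should react while the hindered tertiary C3 hydroxyl does not, and C4 keeps its configuration because the C–O bond is not broken.

**Step 14**
Reactants: 19 (3R,3aS,4S,8aS)-3-hydroxy-6,8a-dimethyl-3-(propan-2-yl)-1,2,3,3a,4,7,8,8a-octahydroazulen-4-yl 4-(acetyloxy)benzoate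
Product: 20 (3R,3aS,4S,8aS)-3-hydroxy-6,8a-dimethyl-3-(propan-2-yl)-1,2,3,3a,4,7,8,8a-octahydroazulen-4-yl 4-hydroxybenzoate (target)
Conditions: pyrrolidine, CH2Cl2, 0 °C
Reagents that add atoms: none
Why: Aminolysis of the activated aryl acetate should be much faster than attack on the hindered secondary benzoate, so only the phenol is released.

**Compound list**

1 | 3-methylcyclopent-2-en-1-one | CC1=CC(=O)CC1 | starting material
2 | 3-(bromomethyl)cyclopent-2-en-1-one | BrCC1=CC(=O)CC1 | intermediate
3 | but-2-yn-1-ol | CC#CCO | starting material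
4 | 3-[(but-2-yn-1-yloxy)methyl]cyclopent-2-en-1-one | CC#CCOCC1=CC(=O)CC1 | intermediate
5 | (1R,5S)-5-[(but-2-yn-1-yloxy)methyl]-6-oxabicyclo[3.1.0]hexan-2-one | CC#CCOC[C@@]12CCC(=O)[C@@H]1O2 | intermediate
6 | (1S,2R,5S)-5-[(but-2-yn-1-yloxy)methyl]-2-(propan-2-yl)-6-oxabicyclo[3.1.0]hexan-2-ol (OH cis to the epoxide oxygen) | CC#CCOC[C@@]12CC[C@@](O)(C(C)C)[C@@H]1O2 | intermediate
7 | (1R)-3-[(but-2-yn-1-yloxy)methyl]-1-(propan-2-yl)cyclopent-2-en-1-ol | CC#CCOCC1=C[C@](O)(C(C)C)CC1 | intermediate
8 | {[(1R)-3-[(but-2-yn-1-yloxy)methyl]-1-(propan-2-yl)cyclopent-2-en-1-yl]oxy}(triethyl)silane | CC#CCOCC1=C[C@](O[Si](CC)(CC)CC)(C(C)C)CC1 | intermediate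
9 | 1-[(1S,2R)-5-methylidene-2-(propan-2-yl)-2-[(triethylsilyl)oxy]cyclopentyl]but-2-yn-1-ol (side chain cis to the silyloxy group; carbinol carbon either configuration) | CC#CC(O)[C@@H]1C(=C)CC[C@@]1(O[Si](CC)(CC)CC)C(C)C | intermediate
10 | 1-[(1R,2R)-5-methylidene-2-(propan-2-yl)-2-[(triethylsilyl)oxy]cyclopentyl]but-2-yn-1-one | CC#CC(=O)[C@@H]1C(=C)CC[C@@]1(O[Si](CC)(CC)CC)C(C)C | intermediate
11 | diethyl 2-methylidenepropanedioate | C=C(C(=O)OCC)C(=O)OCC | starting material
12 | diethyl 2-{[(1R,2R,3R)-2-(but-2-ynoyl)-1-methyl-3-(propan-2-yl)-3-[(triethylsilyl)oxy]cyclopentyl]methyl}propanedioate | CC#CC(=O)[C@@H]1[C@@](C)(CC(C(=O)OCC)C(=O)OCC)CC[C@@]1(O[Si](CC)(CC)CC)C(C)C | intermediate (not isolated)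
13 | diethyl (3R,3aR,8aR)-6,8a-dimethyl-4-oxo-3-(propan-2-yl)-3-[(triethylsilyl)oxy]-1,2,3,3a,4,8a-hexahydroazulene-7,7(8H)-dicarboxylate (trans ring fusion) | CC1=CC(=O)[C@@H]2[C@@](C)(CC1(C(=O)OCC)C(=O)OCC)CC[C@@]2(O[Si](CC)(CC)CC)C(C)C | intermediate
14 | ethyl (3R,3aR,8aR)-6,8a-dimethyl-4-oxo-3-(propan-2-yl)-3-[(triethylsilyl)oxy]-1,2,3,3a,4,7,8,8a-octahydroazulene-7-carboxylate (C7 either configuration) | CC1=CC(=O)[C@@H]2[C@@](C)(CC1C(=O)OCC)CC[C@@]2(O[Si](CC)(CC)CC)C(C)C | intermediate (not isolated)
15 | (3R,3aR,8aS)-6,8a-dimethyl-3-(propan-2-yl)-3-[(triethylsilyl)oxy]-2,3,3a,7,8,8a-hexahydroazulen-4(1H)-one | CC1=CC(=O)[C@@H]2[C@@](C)(CC1)CC[C@@]2(O[Si](CC)(CC)CC)C(C)C | intermediate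
16 | (3R,3aR,8aS)-3-hydroxy-6,8a-dimethyl-3-(propan-2-yl)-2,3,3a,7,8,8a-hexahydroazulen-4(1H)-one | CC1=CC(=O)[C@@H]2[C@@](C)(CC1)CC[C@@]2(O)C(C)C | intermediate
17 | (3R,3aS,4S,8aS)-6,8a-dimethyl-3-(propan-2-yl)-1,2,3,3a,4,7,8,8a-octahydroazulene-3,4-diol | CC1=C[C@H](O)[C@@H]2[C@@](C)(CC1)CC[C@@]2(O)C(C)C | intermediate
18 | 4-(acetyloxy)benzoyl chloride | CC(=O)Oc1ccc(cc1)C(Cl)=O | starting material
19 | (3R,3aS,4S,8aS)-3-hydroxy-6,8a-dimethyl-3-(propan-2-yl)-1,2,3,3a,4,7,8,8a-octahydroazulen-4-yl 4-(acetyloxy)benzoate | CC1=C[C@H](OC(=O)c2ccc(OC(C)=O)cc2)[C@@H]2[C@@](C)(CC1)CC[C@@]2(O)C(C)C | intermediate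
20 | (3R,3aS,4S,8aS)-3-hydroxy-6,8a-dimethyl-3-(propan-2-yl)-1,2,3,3a,4,7,8,8a-octahydroazulen-4-yl 4-hydroxybenzoate | CC1=C[C@H](OC(=O)c2ccc(O)cc2)[C@@H]2[C@@](C)(CC1)CC[C@@]2(O)C(C)C | target

**Total step count:** 14
**Longest linear sequence:** 14 steps (1 to 20)

**Steps most likely to fail**

1. Step 9 (Proposed new method). What may go wrong: hydride or alkoxide attack on the ynone under the iron-hydride conditions, or protonation of the malonate and its loss to intermolecular paths before the seven-membered ring closes. The fallback uses known chemistry and moves the radical step in front of the ynone. It sets out from 9: iron-hydride reductive olefin coupling of 9 with 11 (Fe(acac)3, PhSiH3, EtOH/THF, 40 °C), run on the propargylic alcohol where no conjugate acceptor is present, should give diethyl 2-{[(1R,2S,3R)-2-(1-hydroxybut-2-yn-1-yl)-1-methyl-3-(propan-2-yl)-3-[(triethylsilyl)oxy]cyclopentyl]methyl}propanedioate F1. Dess–Martin oxidation then gives 12, now isolated, and Cs2CO3 in MeCN closes ring B by intramolecular Michael addition. The fallback comes back to the route at 13.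

2. Step 3. What may go wrong: slow iminium formation with the five-membered enone, giving low conversion and eroded enantioselectivity. The fallback sets out from 4: Corey–Bakshi–Shibata reduction ((R)-Me-CBS oxazaborolidine, catecholborane, toluene, −78 °C, chosen so that the alkyne is not hydroborated) should give (1S)-3-[(but-2-yn-1-yloxy)methyl]cyclopent-2-en-1-ol F2. Hydroxyl-directed epoxidation (VO(acac)2, t-BuOOH, CH2Cl2) should give the syn epoxy alcohol (1S,2S,5S)-5-[(but-2-yn-1-yloxy)methyl]-6-oxabicyclo[3.1.0]hexan-2-ol F3, and Dess–Martin oxidation returns the epoxy ketone. The fallback comes back to the route at 5.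

3. Step 7. What may go wrong: bond formation on the isopropyl face (poor facial selectivity at C3a), or oxygen-to-oxygen silyl migration in the lithium alkoxide product. The fallback sets out from 7: the rearrangement is run on the unprotected alcohol as its dianion (n-BuLi, 2.2 equiv, THF, −78 °C), where the lithium alkoxide on C3 should hold the carbanion on its own face, to give (1R,2S)-2-(1-hydroxybut-2-yn-1-yl)-3-methylidene-1-(propan-2-yl)cyclopentan-1-ol F4. Double silylation (TESOTf, 2,6-lutidine, CH2Cl2) should give triethyl({(1R,2S)-3-methylidene-1-(propan-2-yl)-2-{1-[(triethylsilyl)oxy]but-2-yn-1-yl}cyclopentyl}oxy)silane F5, and PPTS in MeOH at 0 °C should free the secondary propargylic alcohol selectively. The fallback comes back to the route at 9.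

**Further compounds**

F1 | step 9 | diethyl 2-{[(1R,2S,3R)-2-(1-hydroxybut-2-yn-1-yl)-1-methyl-3-(propan-2-yl)-3-[(triethylsilyl)oxy]cyclopentyl]methyl}propanedioate | CC#CC(O)[C@@H]1[C@@](C)(CC(C(=O)OCC)C(=O)OCC)CC[C@@]1(O[Si](CC)(CC)CC)C(C)C
F2 | step 3 | (1S)-3-[(but-2-yn-1-yloxy)methyl]cyclopent-2-en-1-ol | CC#CCOCC1=C[C@@H](O)CC1
F3 | step 3 | (1S,2S,5S)-5-[(but-2-yn-1-yloxy)methyl]-6-oxabicyclo[3.1.0]hexan-2-ol | CC#CCOC[C@@]12CC[C@H](O)[C@@H]1O2
F4 | step 7 | (1R,2S)-2-(1-hydroxybut-2-yn-1-yl)-3-methylidene-1-(propan-2-yl)cyclopentan-1-ol | CC#CC(O)[C@@H]1C(=C)CC[C@@]1(O)C(C)C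
F5 | step 7 | triethyl({(1R,2S)-3-methylidene-1-(propan-2-yl)-2-{1-[(triethylsilyl)oxy]but-2-yn-1-yl}cyclopentyl}oxy)silane | CC#CC(O[Si](CC)(CC)CC)[C@@H]1C(=C)CC[C@@]1(O[Si](CC)(CC)CC)C(C)C
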